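The readings are simulated for substances that don't exist; the scatter is artificial.

The length is a ratio: monomer in chains over chains begun.

| setting | oak | alder | cedar | flask |
|---|---|---|---|---|
| free monomer | 9 mM | 36 mM | 18 mM | 18 mM |
| protic impurity | 1.8 mM | 1.8 mM | 1.8 mM | 1.80 mM |
| initiator | 0.90 mM | 0.90 mM | 0.45 mM | 0.90 mM |
| stray impurity | 0.74 mM | 0.74 mM | 0.74 mM | 0.74 mM |
| remark | run made earlier | run made earlier | run made earlier |  |
| time |  |  |  | 1.0 h |

| run | time / min | monomer in chains / % | free monomer / % |
|---|---|---|---|
| oak | 4.00 | 7 | 95 |
| oak | 12.0 | 7 | 87 |
| oak | 20.0 | 6 | 76 |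
| oak | 30.0 | 15 | 73 |
| oak | 50.0 | 23 | 61 |
| oak | 60.0 | 25 | 60 |
| alder | 4.00 | 0 | 97 |
| alder | 12.0 | 10 | 87 |
| alder | 20.0 | 12 | 80 |
| alder | 30.0 | 20 | 78 |
| alder | 50.0 | 34 | 64 |
| alder | 60.0 | 38 | 60 |
| cedar | 5.00 | 0 | 95 |
| cedar | 15.0 | 1 | 90 |
| cedar | 30.0 | 3 | 85 |
| cedar | 40.0 | 4 | 83 |
| cedar | 60.0 | 9 | 85 |

(readings scatter by 2 percentage points)

- the average divides the monomer in chains by the number of chains begun, living and dead together
- the earlier runs do not show the number of chains; that part of a forecast is a guess

* whether the average number of monomer units in a chain (chains begun, living or dead) reaches 20 by 1.0 h (no / yes)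
* average number of monomer units in a chain (chains begun, living or dead) at 1.0 h

In the flask the stray impurity charge is the smaller of the pair, so it is the limiting reagent there. In cedar the initiator charge is the smaller, and the last reading of chains in cedar is 9% of the monomer charge after 60.0 min, against 25% in oak and 38% in alder after 60.0 min, two runs that differ from cedar in both initiator charge and monomer charge. The part of the initiator charge exceeding the stray impurity charge is 17.8%. This surviving share is taken here as the chains begun, a guess the runs cannot test, and oak and alder carry the same two charges as the flask.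

Read as rates, chains gain 25% of the charge in the hour in oak and 38% in alder. Free monomer falls to 60% in oak and 60% in alder, and that slowing is already inside both gains. The protic impurity, if it takes its full charge in monomer, leaves a factor 0.800 in oak, 0.950 in alder and 0.900 in the flask. Dividing out the first two, averaging, and applying the third gives 32.1% in chains for the flask. The reckoning here therefore puts the length in the flask at 36.1, above the length asked.

The forecast differs: no, with a length of 7, on the ground “If killed chains count as begun”.

The flask gives yes, with a length of 30.8 at 1.0 h, having passed the wanted length at 0.602 h.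

    free monomer + initiator → living end + monomer in chains (k = 14.1 M⁻¹ min⁻¹)
    free monomer + living end → monomer in chains + living end, rate k2*[living end]*[free monomer] (k = 37.9 M⁻¹ min⁻¹)
    initiator + stray impurity → spent initiator (k = 7240 M⁻¹ min⁻¹)
    monomer in chains → over-reaction product (k = 1.70 × 10⁻⁵ min⁻¹)
    protic impurity + free monomer → quenched substrate (k = 6.21 M⁻¹ min⁻¹)

At 1.00 h spent initiator holds 81.6% of the initiator charge and the living end 18.4%. Chains at 28.4% of the flask's monomer charge, divided by the surviving share, reckon to 31.9. In oak the same share turns the last reading of chains, 25%, into a length of 14.1.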